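**Retrosynthesis**
1. 1-CQA ⇒ 1-O-(3,4-diacetoxycinnamoyl) 3,4-acetonide quinide. The tertiary ester is made on the bridged lactone, where C1–OH is accessible. The catechol acetates, lactone and acetonide are then removed under near-neutral or acidic conditions, with a lipase unmasking the phenols.
2. Quinide acetonide ⇐ cis-dihydroxylation of a bicyclic lactone alkene. The lactone bridge blocks one face, which sets C3/C4 relative to C5 and C1.
3. Lactone alkene ⇐ E2 of an iodolactone ⇐ iodolactonization of (S)-1-hydroxycyclohex-3-enecarboxylic acid. The ring exists from the Diels–Alder step; the bicycle forms at the iodolactonization.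
4. Hydroxy acid ⇐ asymmetric Diels–Alder of butadiene with 2-acetoxyacrolein. This sets the quaternary C1 stereocentre.

Assumptions:
- The target is the natural (1S,3R,4S,5R)-quinate series. The catalyst enantiomer in Step 3 is chosen to give adduct **5** as drawn.
- 2-Acetoxyacrolein is prepared rather than purchased.

---

**Step 1**
Reactants: **1** pyruvaldehyde dimethyl acetal
Product: **2** 3,3-dimethoxyprop-1-en-2-yl acetate
Conditions: isopropenyl acetate (solvent), TsOH·H2O (2 mol%), reflux, acetone distilled off
Reagents that add atoms: isopropenyl acetate, CC(=O)OC(C)=C (acetyl group)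
Why: Acid-catalysed enol acetylation. Only the CH3 side can enolize usefully, so the terminal enol acetate forms, and removing acetone drives it.

**Step 2**
Reactants: **2**
Product: **3** 2-acetoxyacrolein
Conditions: Amberlyst-15 (H+), THF/H2O 10:1, 0 °C→rt, 3 h; careful low-temperature concentration; use at once as a CH2Cl2 solution
Reagents that add atoms: water, O (aldehyde oxygen)
Why: Acid hydrolysis of the dimethyl acetal. The enol acetate survives brief mild aqueous acid.

**Step 3**
Reactants: **3** 2-acetoxyacrolein; **4** 1,3-butadiene (5 equiv)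
Product: **5** (1S)-1-formylcyclohex-3-en-1-yl acetate
Conditions: chiral oxazaborolidinium triflimide (10 mol%; diarylprolinol-derived B-Me oxazaborolidine + Tf2NH), CH2Cl2, −78→−40 °C, 48 h, sealed
Reagents that add atoms: none
Why: Catalytic enantioselective Diels–Alder. The Lewis acid-bound acyloxyacrolein exposes one face to the diene, forming the cyclohexene and the quaternary C1 (O up, CHO down in the SMILES frame).

**Step 4**
Reactants: **5**
Product: **6** (1S)-1-hydroxycyclohex-3-ene-1-carbaldehyde
Conditions: K2CO3 (0.2 equiv), MeOH, 0 °C, 1 h; NH4Cl quench; crude used directly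
Reagents that add atoms: none
Why: Base methanolysis of the tertiary acetate. C1 has no α-H and is not touched, so its configuration is kept.

**Step 5**
Reactants: **6**
Product: **7** (1S)-1-hydroxycyclohex-3-ene-1-carboxylic acid
Conditions: NaClO2, NaH2PO4, 2-methyl-2-butene, t-BuOH/H2O 3:1, 0 °C→rt, 3 h
Reagents that add atoms: sodium chlorite, [Na+].[O-]Cl=O (oxygen)
Why: Pinnick oxidation. It is chemoselective for the aldehyde, leaves the alkene and tertiary alcohol alone, and does not touch C1.

**Step 6**
Reactants: **7**
Product: **8** 1-hydroxy-4-iodo-6-oxabicyclo[3.2.1]octan-7-one (I trans to the lactone O)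
Conditions: I2 (3 equiv), NaHCO3 (3 equiv), CH2Cl2/H2O 1:1, 0 °C→rt, 16 h, dark; Na2S2O3 quench
Reagents that add atoms: iodine, II
Why: Iodolactonization. The carboxylate attacks the iodonium 5-exo from the face cis to C1–COOH, so the lactone O (future C5–O) is cis to the carboxyl and I is trans-diaxial (future C4). This fixes C5 and C4 relative to C1.

**Step 7**
Reactants: **8**
Product: **9** 1-hydroxy-6-oxabicyclo[3.2.1]oct-3-en-7-one
Conditions: DBU (3 equiv), toluene, 80 °C, 8 h
Reagents that add atoms: none
Why: E2 elimination. The only H anti-periplanar to the axial iodide is the axial H on C3, so the C3=C4 alkene forms regiospecifically. No stereocentre is changed.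

**Step 8**
Reactants: **9**
Product: **10** (−)-quinide (quinic acid 1,5-lactone)
Conditions: OsO4 (5 mol%), NMO, acetone/H2O 10:1, rt, 16 h
Reagents that add atoms: osmium tetroxide, O=[Os](=O)(=O)=O; N-methylmorpholine N-oxide, C[N+]1([O-])CCOCC1 (hydroxyl oxygens)
Why: Upjohn syn-dihydroxylation. Osmylation occurs from the face opposite the diaxial lactone bridge. This places the C3 and C4 OH groups cis and on the same face as C1–OH, and anti to C5–O, which is the quinic acid configuration.

**Step 9**
Reactants: **10**
Product: **11** 3,4-O-isopropylidene quinide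
Conditions: 2,2-dimethoxypropane (4 equiv), TsOH·H2O (5 mol%), acetone, rt, 6 h
Reagents that add atoms: 2,2-dimethoxypropane, COC(C)(C)OC (isopropylidene)
Why: Acetonide formation. Only the cis-3,4-diol closes a five-membered ketal; the tertiary C1–OH stays free and no stereocentre is altered.

**Step 10**
Reactants: **12** caffeic acid
Product: **13** (E)-3,4-diacetoxycinnamic acid
Conditions: Ac2O (4 equiv), pyridine, 0 °C→rt, 3 h; then THF/H2O, 1 h (breaks the mixed anhydride); 1 M HCl
Reagents that add atoms: acetic anhydride, CC(=O)OC(C)=O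
Why: Phenol acetylation. Aqueous work-up restores the free carboxylic acid, and the E-alkene is unchanged.

**Step 11**
Reactants: **13**
Product: **14** (E)-3,4-diacetoxycinnamoyl chloride
Conditions: (COCl)2 (1.5 equiv), DMF (cat.), CH2Cl2, 0 °C→rt, 2 h; evaporate
Reagents that add atoms: oxalyl chloride, ClC(=O)C(=O)Cl (chlorine)
Why: Vilsmeier-type acid chloride formation under neutral conditions that keep the aryl acetates.

**Step 12**
Reactants: **11**; **14** (3 equiv)
Product: **15** 1-O-(3,4-diacetoxycinnamoyl)-3,4-O-isopropylidene quinide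
Conditions: DMAP (1.5 equiv), Et3N (4 equiv), CH2Cl2, 0 °C→40 °C, 24 h
Reagents that add atoms: none
Why: DMAP-catalysed acylation of the tertiary alcohol. It works here because in the bridged lactone C1–OH is equatorial, whereas in the open quinate it is axial and 1,3-diaxial to O3. Acylation is at oxygen, so C1 is unchanged.

**Step 13**
Reactants: **15**
Product: **16** 3,4-O-isopropylidene-1-O-caffeoylquinic acid (free catechol, free carboxylic acid)
Conditions: Candida antarctica lipase B (immobilized, hydrolase EC 3.1.1.3), 0.1 M phosphate pH 8.0/acetone 2:1, sodium ascorbate (5 mol%), N2, 30 °C, pH-stat with 0.1 M NaOH, 24 h; filter; acidify to pH 3 at 0 °C; EtOAc extraction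
Reagents that add atoms: water, O (phenol OH and carboxylic acid)
Why: Enzymatic hydrolysis. The serine hydrolase cleaves the unhindered aryl acetates without strong base, avoiding catechol oxidation, and cannot reach the hindered tertiary cinnamate. At pH 8 the strained, α-acyloxy-activated lactone opens to the carboxylate. No stereocentre is touched.

**Step 14**
Reactants: **16**
Product: **17** 1-O-caffeoylquinic acid (target)
Conditions: TFA/H2O 1:1, 0 °C→rt, 3 h; lyophilize; prep. RP-HPLC (C18, H2O/MeCN, 0.1% HCOOH)
Reagents that add atoms: none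
Why: Acid-catalysed acetonide hydrolysis liberates the cis-3,4-diol. The tertiary cinnamate and the stereocentres are stable.

---

**Compound list**

| No. | Name | SMILES | Role |
|---|---|---|---|
| 1 | pyruvaldehyde dimethyl acetal | CC(=O)C(OC)OC | starting material |
| 2 | 3,3-dimethoxyprop-1-en-2-yl acetate | C=C(OC(C)=O)C(OC)OC | intermediate |
| 3 | 2-acetoxyacrolein | C=C(OC(C)=O)C=O | intermediate |
| 4 | 1,3-butadiene | C=CC=C | starting material |
| 5 | (1S)-1-formylcyclohex-3-en-1-yl acetate | CC(=O)O[C@]1(C=O)CC=CCC1 | intermediate |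
| 6 | (1S)-1-hydroxycyclohex-3-ene-1-carbaldehyde | O[C@]1(C=O)CC=CCC1 | intermediate |
| 7 | (1S)-1-hydroxycyclohex-3-ene-1-carboxylic acid | O[C@]1(C(=O)O)CC=CCC1 | intermediate |
| 8 | 1-hydroxy-4-iodo-6-oxabicyclo[3.2.1]octan-7-one (I up, lactone O down) | O[C@@]12C[C@@H](OC1=O)[C@H](I)CC2 | intermediate |
| 9 | 1-hydroxy-6-oxabicyclo[3.2.1]oct-3-en-7-one | O[C@@]12C[C@@H](OC1=O)C=CC2 | intermediate |
| 10 | (−)-quinide (1,3,4-trihydroxy-6-oxabicyclo[3.2.1]octan-7-one) | O[C@@]12C[C@@H](OC1=O)[C@H](O)[C@H](O)C2 | intermediate |
| 11 | 3,4-O-isopropylidene quinide | O[C@@]12C[C@@H](OC1=O)[C@@H]3OC(C)(C)O[C@@H]3C2 | intermediate |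
| 12 | caffeic acid | OC(=O)/C=C/c1ccc(O)c(O)c1 | starting material |
| 13 | (E)-3,4-diacetoxycinnamic acid | CC(=O)Oc1ccc(/C=C/C(=O)O)cc1OC(C)=O | intermediate |
| 14 | (E)-3,4-diacetoxycinnamoyl chloride | CC(=O)Oc1ccc(/C=C/C(=O)Cl)cc1OC(C)=O | intermediate |
| 15 | 1-O-(3,4-diacetoxycinnamoyl)-3,4-O-isopropylidene quinide | CC(=O)Oc1ccc(/C=C/C(=O)O[C@@]23C[C@@H](OC2=O)[C@@H]4OC(C)(C)O[C@@H]4C3)cc1OC(C)=O | intermediate |
| 16 | 3,4-O-isopropylidene-1-O-caffeoylquinic acid | O=C(/C=C/c1ccc(O)c(O)c1)O[C@]2(C(=O)O)C[C@@H](O)[C@@H]3OC(C)(C)O[C@@H]3C2 | intermediate |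
| 17 | 1-O-caffeoylquinic acid, (1S,3R,4S,5R) | O=C(/C=C/c1ccc(O)c(O)c1)O[C@]1(C(=O)O)C[C@@H](O)[C@H](O)[C@H](O)C1 | target |

**Total steps:** 14 (12 in the main sequence plus the 2-step side-chain branch, Steps 10–11).
**Longest linear sequence:** 12 steps (Steps 1–9, then 12, 13, 14).

**Three steps most likely to fail**
1. **Step 3 (asymmetric Diels–Alder).** Butadiene is a poor diene, and 2-acetoxyacrolein is prone to polymerization, so yield or ee may be low. Fallback: run a racemic BF3·OEt2-promoted Diels–Alder, then resolve hydroxy acid **7** by crystallizing its diastereomeric salt with whichever enantiomer of 1-phenylethylamine delivers the S acid, and continue unchanged.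
2. **Step 12 (tertiary acylation).** The tertiary, hindered bridgehead OH may acylate incompletely. Fallback: acylate **11** with a Meldrum's-acid-derived malonyl ketene to give the 1-O-malonate, then Knoevenagel–Doebner condensation with 3,4-diacetoxybenzaldehyde to build the (E)-cinnamate in place.
3. **Step 13 (enzymatic deacetylation and lactone opening).** The lipase may stall on the lipophilic substrate, or the lactone may open too slowly at pH 8. Fallback: redo Steps 10–12 with a 3,4-bis(MOM-oxy)cinnamoyl chloride, open the lactone with LiOH in THF/H2O at 0 °C, and remove the MOM and acetonide groups together with aqueous HCl/MeOH.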